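Slowness does not enter here. The south run, with the Q of elm, stops falling by 2.50 d, well inside the 10 d allowed, and maple holds more Q. Both flasks are therefore taken at rest, under thermodynamic control, and the reckoning follows the fraction of E left.

| flask | E | Z | Q | remark | time |
|---|---|---|---|---|---|
| north-west | 0.020 M | 0.060 M | 0.87 mM | run made earlier |  |
| south-east | 0.020 M | 0.060 M | 4.1 mM | run made earlier |  |
| south | 0.017 M | 0.060 M | 0.78 mM | run made earlier |  |
| elm | 0.020 M | 0.0600 M | 0.78 mM |  | 10 d |
| maple | 0.010 M | 0.0600 M | 3.0 mM |  | 10 d |

| run | time / d | D / % |
|---|---|---|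
| north-west | 0.417 | 21.9 |
| north-west | 0.625 | 21.8 |
| north-west | 1.04 | 19.3 |
| north-west | 1.67 | 17.8 |
| north-west | 3.00 | 15.5 |
| north-west | 5.00 | 15.9 |
| south-east | 0.417 | 14.4 |
| south-east | 0.625 | 15.2 |
| south-east | 1.04 | 14.8 |
| south-east | 1.67 | 14.7 |
| south-east | 3.00 | 15.1 |
| south-east | 5.00 | 14.6 |
| south | 0.417 | 22.0 |
| south | 0.833 | 20.4 |
| south | 1.25 | 18.6 |
| south | 2.50 | 15.2 |
| south | 5.00 | 16.0 |

(scatter of a reading: 0.5 percentage points)

- what is said of D includes L
- L is a solid; its amount is given per volume of the solution
- the numbers in the tables scatter with a standard deviation of 0.5 percentage points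
- steps under discussion: E + Z <-> J; D + Q <-> G + Q; E + Z <-> D; D + Q <-> J + Q; L <-> D

* which of the two ends with the higher amount of D, in percent of the E charged ("neither" if they lie within 2 percentage points) (elm / maple / neither)
* D at the end, in percent of the E charged, elm
* D at the end, in percent of the E charged, maple

Take rest to mean constant proportions among D, J and G, with the odds of E left against E reacted inversely proportional to free Z, the Z not yet taken up. The flat south-east run averages 14.8% as D. Elm shares its charges of E and Z, so this reading estimates elm. It also serves as the estimated lower bound for maple, whose smaller charge of E leaves more free Z.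

The upper bound comes from the worst case, with E wholly reacted. The free-Z ceiling, charge of Z less charge of E in maple over the same in elm, is 1.25, which gives 18.5%. That tightens, since little E is left to gain at high conversion and free Z barely differs at low. With E near half reacted in elm, a free-Z ratio of 1.10 raises D by a factor of 1.05, about the largest found by hand, so the top, reckoned from the same scattered average, is 15.5%. The spread stays under the margin, give or take the scatter of 0.5 percentage points.

The forecast says neither, with elm 15.3% (14.3% to 17%) and maple 15% (13.8% to 16.5%), on the ground that “Q therefore only speeds the approach to equilibrium”. Its maple value lies inside the bracket; its elm value stands above this reckoning's 14.8%.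

The flask gives neither: elm 15.0%, maple 15.6%.

    E + Z ⇌ J (K = 50.0 /M, k = 1.30 × 10⁻⁴ /M/s)
    D + Q ⇌ G + Q, rate k2*[Q]*[D] forward; the back reaction follows from the equilibrium constant (K = 0.480, k = 0.00510 /M/s)
    E + Z ⇌ D (K = 14.0 /M, k = 3.00 × 10⁻⁴ /M/s)
    D + Q ⇌ J + Q, rate k4*[Q]*[D] forward; the back reaction follows from the equilibrium constant (k = 0.0150 /M/s)
    L ⇌ D, rate k5*(cs5 - [D]) while solid is left; crystals form when [D] > cs5 (solubility = 9.20 mM, k = 1.10 × 10⁻⁴ /s)

In maple, D was made 1.26 times as fast as it was used up at 0.259 d, while Q passed D on to J and G. At 5.00 d E in maple stood at 21.3%, and at 100 d it still stood at 21.3%. Maple's D is 1.04 times elm's, under the ceiling. A flask like maple with 0.024 M of Z, set against one with 0.015 M, has a ceiling of 2.80, and the first flask's D stands 1.31 times as high as the second's.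

(Readings and results were computed with constants of no real substance, and the scatter is random.)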